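## Structural features

The target is a diaryl ether: the oxygen joins C8 of a 6-hydroxy-3-pentylisocoumarin (benzene ring A fused to the pyranone) to C1' of a second benzene, ring B. Ring B is hexasubstituted and carries in turn the ether oxygen (C1'), a hydroxyl (C2'), its only hydrogen (C3'), a second hydroxyl (C4'), the carboxylic acid (C5') and a pentyl chain (C6'). It is therefore an olivetolic acid with an extra oxygen between the pentyl group and one hydroxyl. There is no stereocentre, so every problem is one of regiochemistry and crowding: the ether oxygen is flanked by two ortho substituents on ring B and by the carbon that carries the lactone carbonyl on ring A. The fragile groups are the 2,4-dihydroxybenzoic acid of ring B (loss of CO2 in hot acid), the enol lactone (opening in aqueous base) and the free phenols (oxidation). The real difficulty is ring B with six different contiguous substituents, together with the hindered ether bond, which a late coupling of two finished rings would have to force. The key step exploits that C1' can be the alpha carbon of an aryloxyketene whose vinyl arm is C6' (pentyl) and C5' (ester), that C4' can be the ketene carbonyl carbon, and that C2'–C3' can come from an alkoxyalkyne, so the ether is made by alkylation at an sp3 carbon before ring B exists. Ring A then needs only a bromine ortho to the ether oxygen and a methoxy group para to that bromine, from which C1 and the C3–C4 unit of the lactone are added later.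

## Logic of the disconnections

**21 to 20.** Three alkyl–oxygen bonds are cut: O–CH3 of the ring A ether, O–C2H5 at C2' and O–CH3 of the C5' ester. The free acid loses CO2 easily and the triphenol is oxidisable, so all three are unveiled last and in one operation by one Lewis acid. The forward step must leave the enol lactone and the diaryl ether alone and must stay cold enough to keep the carboxyl.

**20 to 14 and 18.** The pyranone ring is cut at C4–C4a and at O2–C3. The carboxyl of 14 can direct a metal to the only free ortho C–H, the future C4a, so the lactone with its pentyl chain reduces to a benzoic acid and a six-carbon acyl ylide. The forward step demands carboxylate-directed C–H functionalisation beside a crowded ether, with tolerance of the phenol and ester of ring B.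

**18 to 15 and 16.** The bond between the ketone carbon and the ylide carbon is cut, which is the acylation of a sulfur ylide and asks nothing special.

**14 to 13.** The aryl–carboxyl bond (C8a–C1) is cut back to a bromide. A bromide is inert through the enolate, acid, ketene and thermal chemistry before it, whereas an ester in that position would invite Dieckmann closure onto the aryloxyacetate enolate. The forward step must carbonylate a hindered, electron-rich aryl bromide in the presence of a phenol.

**13 to 7 and 8.** Ring B is cut at C3'–C4', C1'–C2' and C4'–C5' (in the forward sense the C1'–C4' bond of 7 is broken on the way). The hexasubstituted ring and the hindered ether collapse to an acyclic acid chloride, whose ether is on sp3 carbon, and a two-carbon alkyne. Every substituent position follows from connectivity. The forward step must form and trap a ketene, control the [2+2] regiochemistry and the sense of ring opening, and start from the E alkene.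

**7 to 6 to 5.** Only functional groups change: C–Cl from C–OH, and the acid from a tert-butyl ester. The two carboxyls are made different from the outset. A symmetric diester would need mono-hydrolysis under base of a glutaconate whose acidic C–H lets the double bond move, so the site of hydrolysis would be uncertain. Acid cleavage of a tert-butyl ester avoids base; the demand is that the E geometry survives.

**5 to 3 and 4.** The C1'–C6' bond is cut. It joins an enolisable alpha-aryloxy ester carbon to the beta carbon of an ynoate that already carries the pentyl chain and the methyl ester. Which carboxyl sits next to the ether is thereby fixed by construction, not by substitution on an allylic bromide, where direct and allylic displacement would place different esters next to oxygen. The forward step must add in conjugate fashion and not at the ester carbonyl, and must deliver the E alkene.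

**3 to 1 and 2.** The O–CH2 bond is cut, a Williamson ether synthesis on an unhindered phenol.

## Other disconnections considered

**Alternative 1:** Ring A is cut at C8–C8a and C4a–C5 (Alder–Rickert).
- Forward step: the ring B phenol methyl 3-hydroxy-4,6-dimethoxy-2-pentylbenzoate A1 would be turned into its 3-aryloxycyclohexenone and then the silyloxy diene A2. A2 would add to the ester-bearing triple bond of methyl deca-2,4-diynoate A3, and the bicyclo[2.2.2]octadiene would expel ethene to give A4. A 6-endo closure of ester onto alkyne would then give the lactone.
- In favour: this is a known reaction class. The 1-aryloxy-3-silyloxy pattern of A2 puts the ester next to the ether, and A4 already holds C1, C3, C4 and the pentyl chain.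
- Against: the step does nothing for ring B. A1, a pentasubstituted phenol with a hindered C1' hydroxyl, needs its own multistep synthesis and must then be attached as a vinylogous ester. A3 is a sensitive diyne, ethene loss needs high temperature, and 5-exo closure can compete with 6-endo.
- Comparison: on precedent it is the better plan, and its regiochemistry is equally connectivity-controlled. For ring A alone it is the equal or the better (two operations against carbonylation plus annulation). On structure it is weaker, since the key step makes the easier ring and leaves the hexasubstituted one to be prepared separately. Overall it should be longer.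

**Alternative 2:** Ring A is cut at C5–C6 (vinylogous Dieckmann on a pyranone).
- Forward step: LiN(SiMe3)2 would deprotonate the 4-methyl group of the pyranone acrylate A5. The vinylogous enolate would attack the acrylate ester, and loss of methoxide and tautomerisation would give A6.
- In favour: no transition metal is needed, the lactone and pentyl chain come from a simple pyranone, aromatisation drives the closure, and the C6 hydroxyl arrives free. On the last point it is better than the chosen plan, with one ether fewer to cleave.
- Against: A5 is a tetrasubstituted beta-aryloxy acrylate whose ester must be cis to the pyranone, and it would have to be assembled from the hindered phenol A1. The alpha-CH2 of the 6-pentyl group is also vinylogously acidic, and the pyranone is sensitive to nucleophiles.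
- Comparison: the mechanism is simple polar chemistry and in that respect the equal of, or safer than, the chosen key step. Structurally it shares the weakness of alternative 1, because ring B and the hindered ether are not addressed, so the total count should exceed that of the chosen plan.

**Alternative 3:** Ring B is cut at C5'–C6' and C3'–C4' in reduced form (Michael–Dieckmann, late aromatisation).
- Forward step: dimethyl malonate A8 would add to the alpha-aryloxy enone A7 under NaOMe, and the methyl ketone enolate would close onto a malonate ester to give the trans dione ester A9. A separate dehydrogenation would give the resorcinol.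
- In favour: this is the classical route to olivetolates, the ether is again set on a simple phenol, and the same ring A handles allow the same end-game. Both ring B hydroxyls arrive free, so no ethyl ether needs cleaving.
- Against: the enone is deactivated by its oxygen donor and beta-alkyl group. Making A7 needs regiocontrol between the two alpha positions of an aryloxyacetone. In the oxidation step, loss of the aryloxy group is a second way to reach an aromatic ring. Two free phenols would then be carried through the palladium and rhodium steps.
- Comparison: on precedent it is the better plan, and on step count to the ring B intermediate it is the equal or slightly the better. The chosen plan is better on oxidation level (ring B is formed aromatic, with no dehydrogenation that could eject the ether) and on positional certainty. Alternative 3 therefore serves as the fallback for the key step.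

Key step: step 5

Remark on the chemistry: 5, 6 and 7 are racemic at the aryloxy-bearing carbon, which becomes the sp2 carbon C1' of ring B. The E isomers drawn are the ones wanted; a minor isomer with the double bond shifted between the aryloxy carbon and the pentyl carbon would give the same ketene 9 by 1,4-dehydrochlorination.

## Route

Step 1
Reactants: 1 2-bromo-5-methoxyphenol; 2 tert-butyl bromoacetate
Product: 3 tert-butyl 2-(2-bromo-5-methoxyphenoxy)acetate
Conditions: K2CO3, acetone, reflux
Reagents that add atoms: none
Why: Williamson ether synthesis, SN2 attack of the phenoxide on the alpha-bromo ester; the tert-butyl ester is stable to K2CO3.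

Step 2
Reactants: 3 tert-butyl 2-(2-bromo-5-methoxyphenoxy)acetate; 4 methyl oct-2-ynoate
Product: 5 1-tert-butyl 5-methyl (3E)-2-(2-bromo-5-methoxyphenoxy)-3-pentylpent-3-enedioate (racemic)
Conditions: LiN(iPr)2 (LDA), THF, −78 °C; then 4, −78 → −40 °C; AcOH
Reagents that add atoms: none
Why: Michael addition of a lithium ester enolate to an alkynoate; the first adduct is reprotonated by the acidic C–H of the product to a delocalised glutaconate anion, which stops further addition. C-protonation beside the aryloxy group should place the bulky C2 substituent trans to the methyl ester (E). The tert-butyl ester suppresses Claisen self-condensation and the aryl bromide is inert to the amide base at −78 °C.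

Step 3
Reactants: 5 1-tert-butyl 5-methyl (3E)-2-(2-bromo-5-methoxyphenoxy)-3-pentylpent-3-enedioate
Product: 6 (3E)-2-(2-bromo-5-methoxyphenoxy)-5-methoxy-5-oxo-3-pentylpent-3-enoic acid (racemic)
Conditions: CF3CO2H, CH2Cl2, 0 °C → rt
Reagents that add atoms: none
Why: Acidolysis of the tert-butyl ester through the tert-butyl cation; the methyl ester, the enoate and both aryl ethers are inert. No base is present that could move the double bond or choose the wrong ester.

Step 4
Reactants: 6 (3E)-2-(2-bromo-5-methoxyphenoxy)-5-methoxy-5-oxo-3-pentylpent-3-enoic acid
Product: 7 methyl (2E)-4-(2-bromo-5-methoxyphenoxy)-5-chloro-5-oxo-3-pentylpent-2-enoate (racemic)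
Conditions: (COCl)2, DMF (cat.), CH2Cl2, 0 °C → rt; evaporate, use at once
Reagents that add atoms: oxalyl chloride, ClC(=O)C(Cl)=O
Why: Acid chloride formation through the Vilsmeier-type chloroiminium salt under base-free conditions. In the E isomer the ester is trans to the acyl group and cannot close onto it.

Step 5
Reactants: 7 methyl (2E)-4-(2-bromo-5-methoxyphenoxy)-5-chloro-5-oxo-3-pentylpent-2-enoate; 8 ethoxyethyne
Product: 13 methyl 3-(2-bromo-5-methoxyphenoxy)-4-ethoxy-6-hydroxy-2-pentylbenzoate, via vinylketene 9 (not isolated), via cyclobutenone 10 (not isolated), via dienylketene 11 (not isolated), via cyclohexadienone 12 (not isolated)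
Conditions: Et3N, 8 (excess), toluene, slow addition of 7 at 0 °C → rt; then 80 °C
Reagents that add atoms: none
Why: Proposed new method: Et3N removes the C4–H of 7 (alpha to the acid chloride and to oxygen, gamma to the enoate) and chloride is lost to give the aryloxy(vinyl)ketene 9, whose carbonyl carbon (C4') is attacked by the nucleophilic CH carbon of the ynol ether (C3') while its alpha carbon (C1') closes onto the ethoxy-bearing carbon (C2'); the closest known reaction types are the Danheiser benzannulation of vinylketenes with alkoxyalkynes and the [2+2] trapping of aryloxyketenes made from aryloxyacetyl chlorides and an amine. The four-membered ring of 10 thus closes by a stepwise polar ketene–alkyne [2+2] whose regiochemistry is fixed by the polarisation of the ynol ether. On warming, 10 opens by a conrotatory four-electron process in which the oxygen donor at C1' rotates outward and the vinyl group inward, giving the (4Z)-dienylketene 11; a wrongly rotated ketene cannot cyclise and should return to 10, so the opening corrects itself. Ring B then closes by a thermal disrotatory six-electron electrocyclisation between C4' and C5', and dienone 12 tautomerises through its acidic C5'–H to the hydrogen-bonded phenol 13. No stereocentre remains, since the C1' centre of 7 and the quaternary centre of 10 are racemic and both end as sp2 carbons of ring B. The E geometry of 7 is needed because it points the ester away from the ketene, which blocks oxa-six-electron closure to a 6-methoxy-2-pyranone and leaves only hydrogen on the inside of the terminus that closes. Dimerisation of 9 is countered by adding 7 slowly to an excess of 8, so that the electron-poor ketene meets the electron-rich alkyne first. The reaction type has not been shown with an oxygen substituent on the ketene carbon or with ketene generation from a beta,gamma-unsaturated acid chloride of this kind, which is why it is put forward as new.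

Step 6
Reactants: 13 methyl 3-(2-bromo-5-methoxyphenoxy)-4-ethoxy-6-hydroxy-2-pentylbenzoate
Product: 14 2-[6-ethoxy-4-hydroxy-3-(methoxycarbonyl)-2-pentylphenoxy]-4-methoxybenzoic acid
Conditions: Pd(OAc)2 (cat.), Xantphos (cat.), CO (1 atm), K2CO3, H2O, 1,4-dioxane, 90 °C; then aq. HCl, 0 °C
Reagents that add atoms: carbon monoxide, [C-]#[O+]; water, O
Why: Palladium-catalysed hydroxycarbonylation: oxidative addition of the aryl bromide to zerovalent palladium, CO insertion and attack of hydroxide on the acylpalladium species. The ring B methyl ester lies between two ortho substituents and beside a phenoxide, so it should resist the aqueous carbonate. Intramolecular C–H arylation is blocked because both positions ortho to the ether on ring B are substituted.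

Step 7
Reactants: 15 hexanoyl chloride; 16 trimethylsulfoxonium iodide
Product: 18 1-[dimethyl(oxo)-λ6-sulfanylidene]heptan-2-one, via dimethylsulfoxonium methylide 17 (not isolated)
Conditions: KOtBu, THF, reflux; then 15, 0 °C → rt
Reagents that add atoms: none
Why: Acylation of the Corey–Chaykovsky methylide; a second equivalent of the methylide removes the proton of the acylated sulfoxonium salt to give the stabilised keto ylide.

Step 8
Reactants: 14 2-[6-ethoxy-4-hydroxy-3-(methoxycarbonyl)-2-pentylphenoxy]-4-methoxybenzoic acid; 18 1-[dimethyl(oxo)-λ6-sulfanylidene]heptan-2-one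
Product: 20 methyl 4-ethoxy-6-hydroxy-3-[(6-methoxy-1-oxo-3-pentyl-1H-isochromen-8-yl)oxy]-2-pentylbenzoate, via keto acid 19 (not isolated)
Conditions: [Cp*RhCl2]2 (cat.), NaOAc, (CF3)2CHOH, 80 °C
Reagents that add atoms: none
Why: Carboxylate-directed C–H activation by trivalent rhodium (acetate-assisted metalation at the only free ortho position), carbene formation from the ylide with loss of DMSO, migratory insertion and protonation give keto acid 19, which cyclodehydrates to the isocoumarin. Annulation of benzoic acids with sulfoxonium ylides is a known reaction type. Silver salts are left out to avoid protodecarboxylation of the electron-rich acid, and ring B has no C–H ortho to a group that could direct the metal.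

Step 9
Reactants: 20 methyl 4-ethoxy-6-hydroxy-3-[(6-methoxy-1-oxo-3-pentyl-1H-isochromen-8-yl)oxy]-2-pentylbenzoate
Product: 21 4,6-dihydroxy-3-[(6-hydroxy-1-oxo-3-pentyl-1H-isochromen-8-yl)oxy]-2-pentylbenzoic acid
Conditions: BBr3 (excess), CH2Cl2, −78 °C → rt; then H2O, 0 °C
Reagents that add atoms: none
Why: Lewis acid dealkylation: BBr3 binds each ether oxygen and the chelated ester carbonyl, and bromide attacks the methyl and ethyl groups in SN2 fashion; cleavage of methyl esters by BBr3 is a known reaction. The enol lactone and the diaryl ether have no alkyl–oxygen bond open to such attack. The acid is freed only on cold hydrolysis of its boron chelate, which limits loss of CO2.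

## Compound list

1 | 2-bromo-5-methoxyphenol | COc1ccc(Br)c(O)c1 | starting material
2 | tert-butyl bromoacetate | CC(C)(C)OC(=O)CBr | starting material
3 | tert-butyl 2-(2-bromo-5-methoxyphenoxy)acetate | COc1ccc(Br)c(OCC(=O)OC(C)(C)C)c1 | intermediate
4 | methyl oct-2-ynoate | CCCCCC#CC(=O)OC | starting material
5 | 1-tert-butyl 5-methyl (3E)-2-(2-bromo-5-methoxyphenoxy)-3-pentylpent-3-enedioate, racemic (S drawn) | CCCCC/C(=C\C(=O)OC)[C@H](Oc1cc(OC)ccc1Br)C(=O)OC(C)(C)C | intermediate
6 | (3E)-2-(2-bromo-5-methoxyphenoxy)-5-methoxy-5-oxo-3-pentylpent-3-enoic acid, racemic (S drawn) | CCCCC/C(=C\C(=O)OC)[C@H](Oc1cc(OC)ccc1Br)C(=O)O | intermediate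
7 | methyl (2E)-4-(2-bromo-5-methoxyphenoxy)-5-chloro-5-oxo-3-pentylpent-2-enoate, racemic (S drawn) | CCCCC/C(=C\C(=O)OC)[C@H](Oc1cc(OC)ccc1Br)C(Cl)=O | intermediate
8 | ethoxyethyne | CCOC#C | starting material
9 | methyl (2E)-4-(2-bromo-5-methoxyphenoxy)-5-oxo-3-pentylpenta-2,4-dienoate (vinylketene) | CCCCC/C(=C\C(=O)OC)C(Oc1cc(OC)ccc1Br)=C=O | intermediate
10 | methyl (2E)-3-[1-(2-bromo-5-methoxyphenoxy)-2-ethoxy-4-oxocyclobut-2-en-1-yl]oct-2-enoate, racemic (one enantiomer drawn) | CCCCC/C(=C\C(=O)OC)[C@@]1(Oc2cc(OC)ccc2Br)C(OCC)=CC1=O | intermediate
11 | methyl (2E,4Z)-4-(2-bromo-5-methoxyphenoxy)-5-ethoxy-7-oxo-3-pentylhepta-2,4,6-trienoate (dienylketene) | CCCCC/C(=C\C(=O)OC)/C(Oc1cc(OC)ccc1Br)=C(OCC)\C=C=O | intermediate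
12 | methyl 3-(2-bromo-5-methoxyphenoxy)-4-ethoxy-6-oxo-2-pentylcyclohexa-2,4-diene-1-carboxylate, racemic | CCCCCC1=C(Oc2cc(OC)ccc2Br)C(OCC)=CC(=O)C1C(=O)OC | intermediate
13 | methyl 3-(2-bromo-5-methoxyphenoxy)-4-ethoxy-6-hydroxy-2-pentylbenzoate | CCCCCc1c(Oc2cc(OC)ccc2Br)c(OCC)cc(O)c1C(=O)OC | intermediate
14 | 2-[6-ethoxy-4-hydroxy-3-(methoxycarbonyl)-2-pentylphenoxy]-4-methoxybenzoic acid | CCCCCc1c(Oc2cc(OC)ccc2C(=O)O)c(OCC)cc(O)c1C(=O)OC | intermediate
15 | hexanoyl chloride | CCCCCC(Cl)=O | starting material
16 | trimethylsulfoxonium iodide | C[S+](C)(C)=O.[I-] | starting material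
17 | dimethylsulfoxonium methylide | C[S+](C)(=O)[CH2-] | intermediate
18 | 1-[dimethyl(oxo)-λ6-sulfanylidene]heptan-2-one | CCCCCC(=O)C=S(C)(C)=O | intermediate
19 | 2-[6-ethoxy-4-hydroxy-3-(methoxycarbonyl)-2-pentylphenoxy]-4-methoxy-6-(2-oxoheptyl)benzoic acid | CCCCCC(=O)Cc1cc(OC)cc(Oc2c(OCC)cc(O)c(C(=O)OC)c2CCCCC)c1C(=O)O | intermediate
20 | methyl 4-ethoxy-6-hydroxy-3-[(6-methoxy-1-oxo-3-pentyl-1H-isochromen-8-yl)oxy]-2-pentylbenzoate | CCCCCc1cc2cc(OC)cc(Oc3c(OCC)cc(O)c(C(=O)OC)c3CCCCC)c2c(=O)o1 | intermediate
21 | 4,6-dihydroxy-3-[(6-hydroxy-1-oxo-3-pentyl-1H-isochromen-8-yl)oxy]-2-pentylbenzoic acid | CCCCCc1cc2cc(O)cc(Oc3c(O)cc(O)c(C(=O)O)c3CCCCC)c2c(=O)o1 | target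

## Step count and least certain steps

Total: 9 steps. Longest linear sequence: 8 steps (steps 1 to 6, 8 and 9, from 1 to 21); step 7 is a one-step side branch.

**Step 5 (key step).**
- Most likely failure: loss of the ketene before it meets the alkyne, by dimerisation or amine-induced oligomerisation. Next most likely is E to Z isomerisation of 7 through its double-bond-shifted tautomer, after which the ester can close onto the ketene and give a pyranone. Acylation of the product phenol by remaining ketene is a lesser risk.
- Fallback (known chemistry, the classical olivetolate construction on the aryloxy series): it sets out from 1 and comes back at 13.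
  - 1 would be alkylated with chloroacetone (K2CO3, acetone) to 1-(2-bromo-5-methoxyphenoxy)propan-2-one F1.
  - Amine-catalysed aldol condensation with hexanal (pyrrolidine, AcOH), which for alpha-oxygenated ketones runs through the more substituted enamine, would give (3Z)-3-(2-bromo-5-methoxyphenoxy)non-3-en-2-one F2 (the same compound as A7).
  - Dimethyl malonate with NaOMe in MeOH at reflux would give methyl 5-(2-bromo-5-methoxyphenoxy)-2-hydroxy-4-oxo-6-pentylcyclohex-1-ene-1-carboxylate F3 (racemic trans, the same compound as A9).
  - Dehydrogenation with DDQ in dioxane would give methyl 3-(2-bromo-5-methoxyphenoxy)-4,6-dihydroxy-2-pentylbenzoate F4.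
  - Ethylation of the C2' hydroxyl, the one not hydrogen-bonded to the ester (EtI, K2CO3, acetone), would return 13.

**Step 2.**
- Most likely failure: attack of the hard lithium enolate at the ester carbonyl of 4 in place of conjugate addition, or base-induced oligomerisation of the ynoate. Protonation to the Z or double-bond-shifted isomer would lower the amount of usable E material.
- Fallback (a soft nucleophile under catalytic base): it sets out from 1 and comes back at 6.
  - 1 and commercial di-tert-butyl bromomalonate (K2CO3, acetone) would give di-tert-butyl 2-(2-bromo-5-methoxyphenoxy)propanedioate F5.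
  - Michael addition of F5 to 4 with catalytic Cs2CO3 in DMF would give 1,1-di-tert-butyl 3-methyl (2E)-1-(2-bromo-5-methoxyphenoxy)-2-pentylprop-2-ene-1,1,3-tricarboxylate F6.
  - CF3CO2H would free 2-(2-bromo-5-methoxyphenoxy)-2-[(2E)-1-methoxy-1-oxooct-2-en-3-yl]propanedioic acid F7, which on gentle warming loses one CO2 to give 6.

**Step 8.**
- Most likely failure: slow C–H metalation beside a carboxylate twisted out of plane by the bulky ortho aryloxy group. Slower turnover would give room for O-alkylation of the acid by the ylide or for incomplete cyclodehydration of 19.
- Fallback (a stronger directing group): it sets out from 14 and comes back at 20.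
  - Amide coupling of 14 with O-methylhydroxylamine hydrochloride (EDC·HCl, Et3N) would give methyl 4-ethoxy-6-hydroxy-3-[5-methoxy-2-(methoxycarbamoyl)phenoxy]-2-pentylbenzoate F8.
  - With [Cp*RhCl2]2, 18 and an acidic additive such as Zn(OTf)2, the N-methoxyamide directs the same acylmethylation, and cyclisation through oxygen with loss of O-methylhydroxylamine would give 20.

**Step 9.**
- Most likely failure: incomplete dealkylation of the hindered, chelated ester after the ethers are gone, or acid-induced loss of CO2 from ring B if exposure is prolonged to force that cleavage.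
- Fallback (staged, with a neutral second stage): it sets out from 20 and comes back at 21.
  - BBr3 at −78 → 0 °C would be stopped at methyl 4,6-dihydroxy-3-[(6-hydroxy-1-oxo-3-pentyl-1H-isochromen-8-yl)oxy]-2-pentylbenzoate F9.
  - The methyl ester of F9 would then be cleaved by SN2 demethylation with LiI in EtOAc at reflux, giving the lithium carboxylate without strong acid; cold acidification would give 21.

## Further compounds

F1 | step 5 | 1-(2-bromo-5-methoxyphenoxy)propan-2-one | COc1ccc(Br)c(OCC(C)=O)c1
F2 | step 5 | (3Z)-3-(2-bromo-5-methoxyphenoxy)non-3-en-2-one | CCCCC/C=C(\Oc1cc(OC)ccc1Br)C(C)=O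
F3 | step 5 | methyl 5-(2-bromo-5-methoxyphenoxy)-2-hydroxy-4-oxo-6-pentylcyclohex-1-ene-1-carboxylate, racemic trans (5R,6S drawn) | CCCCC[C@@H]1[C@@H](Oc2cc(OC)ccc2Br)C(=O)CC(O)=C1C(=O)OC
F4 | step 5 | methyl 3-(2-bromo-5-methoxyphenoxy)-4,6-dihydroxy-2-pentylbenzoate | CCCCCc1c(Oc2cc(OC)ccc2Br)c(O)cc(O)c1C(=O)OC
F5 | step 2 | di-tert-butyl 2-(2-bromo-5-methoxyphenoxy)propanedioate | COc1ccc(Br)c(OC(C(=O)OC(C)(C)C)C(=O)OC(C)(C)C)c1
F6 | step 2 | 1,1-di-tert-butyl 3-methyl (2E)-1-(2-bromo-5-methoxyphenoxy)-2-pentylprop-2-ene-1,1,3-tricarboxylate | CCCCC/C(=C\C(=O)OC)C(Oc1cc(OC)ccc1Br)(C(=O)OC(C)(C)C)C(=O)OC(C)(C)C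
F7 | step 2 | 2-(2-bromo-5-methoxyphenoxy)-2-[(2E)-1-methoxy-1-oxooct-2-en-3-yl]propanedioic acid | CCCCC/C(=C\C(=O)OC)C(Oc1cc(OC)ccc1Br)(C(=O)O)C(=O)O
F8 | step 8 | methyl 4-ethoxy-6-hydroxy-3-[5-methoxy-2-(methoxycarbamoyl)phenoxy]-2-pentylbenzoate | CCCCCc1c(Oc2cc(OC)ccc2C(=O)NOC)c(OCC)cc(O)c1C(=O)OC
F9 | step 9 | methyl 4,6-dihydroxy-3-[(6-hydroxy-1-oxo-3-pentyl-1H-isochromen-8-yl)oxy]-2-pentylbenzoate | CCCCCc1cc2cc(O)cc(Oc3c(O)cc(O)c(C(=O)OC)c3CCCCC)c2c(=O)o1
A1 | alternative 1 | methyl 3-hydroxy-4,6-dimethoxy-2-pentylbenzoate | CCCCCc1c(O)c(OC)cc(OC)c1C(=O)OC
A2 | alternative 1 | methyl 3-{[3-(tert-butyldimethylsilyloxy)cyclohexa-1,3-dien-1-yl]oxy}-4,6-dimethoxy-2-pentylbenzoate | CCCCCc1c(OC2=CC(O[Si](C)(C)C(C)(C)C)=CCC2)c(OC)cc(OC)c1C(=O)OC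
A3 | alternative 1 | methyl deca-2,4-diynoate | CCCCCC#CC#CC(=O)OC
A4 | alternative 1 | methyl 3-[5-(tert-butyldimethylsilyloxy)-3-(hept-1-ynyl)-2-(methoxycarbonyl)phenoxy]-4,6-dimethoxy-2-pentylbenzoate | CCCCCC#Cc1cc(O[Si](C)(C)C(C)(C)C)cc(Oc2c(OC)cc(OC)c(C(=O)OC)c2CCCCC)c1C(=O)OC
A5 | alternative 2 | methyl 4,6-dimethoxy-3-{[(1E)-3-methoxy-1-(4-methyl-2-oxo-6-pentyl-2H-pyran-3-yl)-3-oxoprop-1-en-1-yl]oxy}-2-pentylbenzoate | CCCCCc1cc(C)c(/C(Oc2c(OC)cc(OC)c(C(=O)OC)c2CCCCC)=C\C(=O)OC)c(=O)o1
A6 | alternative 2 | methyl 3-[(6-hydroxy-1-oxo-3-pentyl-1H-isochromen-8-yl)oxy]-4,6-dimethoxy-2-pentylbenzoate | CCCCCc1cc2cc(O)cc(Oc3c(OC)cc(OC)c(C(=O)OC)c3CCCCC)c2c(=O)o1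
A7 | alternative 3 | (3Z)-3-(2-bromo-5-methoxyphenoxy)non-3-en-2-one | CCCCC/C=C(\Oc1cc(OC)ccc1Br)C(C)=O
A8 | alternative 3 | dimethyl malonate | COC(=O)CC(=O)OC
A9 | alternative 3 | methyl 5-(2-bromo-5-methoxyphenoxy)-2-hydroxy-4-oxo-6-pentylcyclohex-1-ene-1-carboxylate, racemic trans (5R,6S drawn) | CCCCC[C@@H]1[C@@H](Oc2cc(OC)ccc2Br)C(=O)CC(O)=C1C(=O)OC
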